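## Analysis of the target

Target 22 is a (2S)-flavanone, that is a 2-arylchroman-4-one. Ring A carries free hydroxyl groups at C5 and C7, ring C is the dihydropyranone, and ring B is joined to C2. Ring B has a 4'-methoxy group flanked by an (E)-3-methylbuta-1,3-dienyl group at C3' and a 3-methylbut-2-enyl (prenyl) group at C5'. C2 is the only stereocentre. It is benzylic, bears the ring oxygen O1 and lies β to the C4 ketone, so it can be lost by retro-oxa-Michael opening to the chalcone or by ionisation of the C2–O1 bond. The conjugated diene and the prenyl alkene are sensitive to acid, electrophiles, radicals and hydrogenation, and the free phenols make ring C easier to open under base. C3' and C5' are equivalent by the local symmetry of ring B, so the two different C5 chains can only be told apart by two different leaving groups. The difficulty is therefore one of ordering: ring-A protecting groups must be removed before the alkenes arrive, and C2 must survive ring closure, deprotection and two couplings. The strategy rests on the C4–C4a bond. C4a is ortho to O1 and to the C5 oxygen and para to the C7 oxygen, and in a 3,5-dioxygenated phenyl ether the two carbons ortho to the ether oxygen are equivalent. A β-aryloxy acid that already carries C2 can therefore close ring C with no regiochemical or stereochemical decision.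

## Retrosynthetic reasoning

**Side chains of ring B (22 ⇒ 20 + 21, 20 ⇒ 17 + 19).** The aryl–prenyl and aryl–dienyl bonds are cut first, because neither alkene would survive the acylation, the debenzylation, the hydroboration or the oxidations earlier in the route. Bromine and iodine in 17 mark the two equivalent positions, and the iodide reacts first. Stille coupling with stannanes 19 and 21 needs no base, so the base-sensitive flavanone and its free phenols are not endangered.

**Phenol protection (17 ⇒ 16).** The two O-benzyl bonds are cut next. Hydrogenolysis is ruled out by the aryl halides now and by the alkenes later, so a Lewis-acid debenzylation is placed before the alkenes are introduced.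

**Ring C (16 ⇒ 14).** The C4–C4a bond is cut, which opens ring C to acid 14. The forward reaction is an intramolecular acylation of a ring activated by three oxygens. Only the two equivalent ortho carbons are within reach of the three-atom tether. No bond to C2 is touched, so the step only has to avoid ionising the benzylic ether.

**Carboxyl group (14 ⇒ 12 ⇒ 10).** The acid is traced back to primary alcohol 12 and then to the terminal alkene of allyl ether 10. The forward steps are an anti-Markovnikov hydroboration–oxidation and an oxidation of the alcohol to the acid. This places the vinyl group next to the stereocentre, which is what an asymmetric allylic substitution delivers.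

**C2–O1 bond (10 ⇒ 7 + 8).** The aryl ether bond at the stereocentre is cut to linear cinnamyl carbonate 7 and phenol 8, which reacts as phenoxide 9. An iridium-catalysed allylic etherification must give the branched ether and set the (S) configuration. This is the only stereo-determining step, and it is placed early, on robust material.

**Cinnamyl carbonate (7 ⇒ 6 ⇒ 5 ⇒ 3 + 4, 3 ⇒ 2 ⇒ 1).** Carbonate 7 comes from allylic alcohol 6, which comes from cinnamate 5. The C=C bond of 5 is cut to aldehyde 3 and stabilised ylide 4. Aldehyde 3 comes from 1 by iodination at the one free position ortho to the phenol, then O-methylation.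

**Dienyl stannane (19 ⇒ 18).** The C–Sn and C–H bonds are cut to enyne 18. A syn-hydrostannation of the alkyne should give the (E)-dienyl stannane in one step.

## Alternatives that were turned down

**Alternative 1: oxocarbenium cyclisation forming C2–C3.**
- Disconnection: C2–C3 is cut with O1–C2 already in place. The substrate A2 is a mixed aryl methyl acetal of the fully substituted ring-B aldehyde, with the ring-A acetyl group masked as an enol silane.
- Forward key step: a confined chiral Brønsted acid expels methanol. The enol-silane carbon C3 attacks the oxocarbenium carbon C2 within the chiral ion pair and gives silyl-protected flavanone A1. Desilylation would then give 22.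
- For: ring B is fully decorated on a simple benzaldehyde before any sensitive heterocycle exists. The end game is a mild desilylation. The stereocentre and ring C arise in one catalytic step.
- Against: an acid strong enough to ionise the acetal can also protonate the diene and the prenyl alkene. A2 combines a mixed acetal, an enol silane and aryl silyl ethers, all acid-labile, and is itself hard to make from a hindered 2-acylphenol. Ionisation can expel the phenoxide instead of methoxide. Enantiocontrol would rest on an ion pair with a flat, aryl-stabilised cation in a ring closure that is not an established substrate class for such catalysts.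
- Comparison: this route is more convergent and has the gentler end game. The chosen route sets the stereocentre with an established reaction type and closes the ring in a step with no stereochemical demand, on halogenated intermediates that tolerate every reagent used.

**Alternative 2: asymmetric hetero-Diels–Alder reaction before ring A.**
- Disconnection: C2–C3 and O1–C8a are cut while ring A is still absent.
- Forward key step: aldehyde 3 and diene A4 combine under a chiral Lewis acid made from Ti(OiPr)4 and BINOL. Loss of methanol and the silyl group gives dihydropyranone A3.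
- For: this cycloaddition of aromatic aldehydes is among the most dependable ways to set an aryl-bearing oxygenated stereocentre. It starts from aldehyde 3 directly. On the stereo-setting step it is at least as strong as the chosen route.
- Against: A3 contains only ring C. A benzene ring with two hydroxyl groups would have to be built onto its enol-ether double bond, a push–pull alkene that is a poor dienophile and a poor acceptor. The acylation, condensation and aromatisation steps needed run under base or oxidants and threaten C2 through β-elimination of the ring oxygen.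
- Comparison: the chosen route buys ring A complete as phenol 8 and needs one bond to fuse it, so it is clearly shorter.

**Alternative 3: ortho-quinone methide cycloaddition with a ring-B styrene.**
- Disconnection: O1–C2 and C3–C4 are cut together.
- Forward key step: a chiral BINOL-derived phosphoric acid ionises acetal A7 to a ring-A ortho-quinone methide with a methoxy group on the methide carbon. This adds to styrene A6 and gives the 2,4-cis 4-methoxychroman A5.
- For: it is the most convergent of the four, making two bonds and ring C in one step from two simple fragments. The C4 configuration is irrelevant because C4 is oxidised later.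
- Against: the cycloaddition has inverse electron demand and needs an electron-rich alkene. In A6 the halogens withdraw electron density and twist the only donor, the 4-methoxy group, out of conjugation. A slow, stepwise cationic pathway with weak control at C2 is likely, because the catalyst binds the quinone-methide oxygen far from C2. A5 holds a very labile benzylic ether on a ring with two alkoxy groups, and turning it into the ketone costs hydrolysis and oxidation at that sensitive carbon.
- Comparison: the chosen route is longer in linear count, but the halogens that hamper this alternative are the same ones that protect C2 in the chosen key step.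

Key step: step 9

Assumption (sense of induction in step 6): the (Sa,Sc,Sc) phosphoramidite is taken to send the phenoxide to the face that gives the (S)-ether, by analogy with the facial preference of this catalyst family for aryl-substituted allyl carbonates and heteroatom nucleophiles. If the first run shows the opposite sense, the (Ra,Rc,Rc) ligand is used and nothing else changes.

## Route

Step 1
Reactants: 1 3-bromo-4-hydroxybenzaldehyde
Product: 2 3-bromo-4-hydroxy-5-iodobenzaldehyde
Conditions: NIS (1.05 equiv), TsOH·H2O (10 mol %), MeCN, rt
Reagents that add atoms: N-iodosuccinimide, O=C1CCC(=O)N1I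
Why: Electrophilic aromatic iodination; the phenol directs to its only free ortho position (the other ortho carbon holds bromine, the para carbon the formyl group), so a single regioisomer is expected.

Step 2
Reactants: 2 3-bromo-4-hydroxy-5-iodobenzaldehyde
Product: 3 3-bromo-5-iodo-4-methoxybenzaldehyde
Conditions: MeI (1.5 equiv), K2CO3 (2 equiv), DMF, 40 °C
Reagents that add atoms: iodomethane, CI
Why: Williamson O-methylation; the phenol is acidic (two ortho halogens, para formyl group) and the small electrophile reaches the flanked oxygen, while the aldehyde is untouched.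

Step 3
Reactants: 3 3-bromo-5-iodo-4-methoxybenzaldehyde; 4 ethyl (triphenylphosphoranylidene)acetate
Product: 5 ethyl (E)-3-(3-bromo-5-iodo-4-methoxyphenyl)prop-2-enoate
Conditions: 4 (1.2 equiv), CH2Cl2, rt
Reagents that add atoms: none
Why: Wittig olefination with a stabilised ylide, which should give the (E)-cinnamate under thermodynamic control of the oxaphosphetane; the aryl halides are inert.

Step 4
Reactants: 5 ethyl (E)-3-(3-bromo-5-iodo-4-methoxyphenyl)prop-2-enoate
Product: 6 (E)-3-(3-bromo-5-iodo-4-methoxyphenyl)prop-2-en-1-ol
Conditions: i-Bu2AlH (2.5 equiv), CH2Cl2, −78 °C; aq. potassium sodium tartrate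
Reagents that add atoms: none
Why: 1,2-Reduction of the conjugated ester by an aluminium hydride at low temperature should give the allylic alcohol with the alkene geometry and both carbon–halogen bonds intact.

Step 5
Reactants: 6 (E)-3-(3-bromo-5-iodo-4-methoxyphenyl)prop-2-en-1-ol
Product: 7 (E)-3-(3-bromo-5-iodo-4-methoxyphenyl)prop-2-enyl methyl carbonate
Conditions: ClCO2Me (1.5 equiv), pyridine (2 equiv), CH2Cl2, 0 °C
Reagents that add atoms: methyl chloroformate, COC(=O)Cl
Why: O-Acylation of the primary allylic alcohol gives the linear carbonate, the usual leaving group for iridium-catalysed allylic substitution because ionisation is made irreversible by loss of CO2.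

Step 6
Reactants: 7 (E)-3-(3-bromo-5-iodo-4-methoxyphenyl)prop-2-enyl methyl carbonate; 8 3,5-bis(benzyloxy)phenol
Product: 10 1-[(1S)-1-[3,5-bis(benzyloxy)phenoxy]prop-2-enyl]-3-bromo-5-iodo-4-methoxybenzene, via lithium 3,5-bis(benzyloxy)phenoxide 9 (not isolated)
Conditions: 8 (2 equiv), n-BuLi (2 equiv), THF, 0 °C; then 7, [Ir(cod)Cl]2 (2 mol %), (Sa,Sc,Sc)-O,O'-(1,1'-binaphthalene-2,2'-diyl) N,N-bis(1-phenylethyl)phosphoramidite (4 mol %, catalyst pre-activated with n-PrNH2, volatiles removed), THF, rt to 50 °C
Reagents that add atoms: none
Why: Iridium-catalysed asymmetric allylic etherification: the cyclometalated iridium–phosphoramidite complex ionises 7 to an allyl complex and phenoxide 9 attacks the aryl-bearing terminus anti to the metal, giving the branched ether; the chiral ligand selects the face of the allyl unit and so sets the future C2 as (S). The ring-B aryl bears no ortho substituent next to the allyl chain, which suits this catalyst, and the carbon–halogen bonds are not expected to add to the monovalent iridium catalyst at this temperature.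

Step 7
Reactants: 10 1-[(1S)-1-[3,5-bis(benzyloxy)phenoxy]prop-2-enyl]-3-bromo-5-iodo-4-methoxybenzene
Product: 12 (3S)-3-[3,5-bis(benzyloxy)phenoxy]-3-(3-bromo-5-iodo-4-methoxyphenyl)propan-1-ol, via B-alkyl-9-borabicyclo[3.3.1]nonane 11 (not isolated)
Conditions: 9-BBN (1.5 equiv), THF, 0 °C to rt; then NaOH (3 M aq.), H2O2 (30%), 0 °C
Reagents that add atoms: hydrogen peroxide, OO
Why: Hydroboration–oxidation; the bulky borane adds boron to the terminal carbon, where it is γ to the ether oxygen and cannot undergo β-alkoxy elimination, and oxidation of the C–B bond gives the primary alcohol without touching the stereocentre.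

Step 8
Reactants: 12 (3S)-3-[3,5-bis(benzyloxy)phenoxy]-3-(3-bromo-5-iodo-4-methoxyphenyl)propan-1-ol
Product: 14 (3S)-3-[3,5-bis(benzyloxy)phenoxy]-3-(3-bromo-5-iodo-4-methoxyphenyl)propanoic acid, via aldehyde 13 (not isolated)
Conditions: TEMPO (20 mol %), PhI(OAc)2 (2.5 equiv), MeCN/H2O (1:1), rt
Reagents that add atoms: water, O
Why: Oxoammonium-mediated oxidation of a primary alcohol to the acid in one pot; aldehyde 13 is hydrated and oxidised on as it forms, under mildly acidic conditions, so the β-aryloxy aldehyde is not exposed to base that would expel the phenoxide.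

Step 9
Reactants: 14 (3S)-3-[3,5-bis(benzyloxy)phenoxy]-3-(3-bromo-5-iodo-4-methoxyphenyl)propanoic acid
Product: 16 (2S)-5,7-bis(benzyloxy)-2-(3-bromo-5-iodo-4-methoxyphenyl)chroman-4-one, via mixed trifluoroacetic anhydride 15 (not isolated)
Conditions: (CF3CO)2O (2 equiv), CH2Cl2, 0 °C to rt; aq. NaHCO3
Reagents that add atoms: none
Why: Trifluoroacetic anhydride converts acid 14 into mixed anhydride 15, whose acyl carbon (C4) is attacked by the ring-A carbon ortho to the ether oxygen; loss of trifluoroacetate and of a proton from the Wheland intermediate forms C4–C4a. This is the intramolecular Friedel–Crafts acylation of a 3-aryloxypropanoic acid to a chroman-4-one, a known closure for activated aryl ethers. Ring C closes as a six-membered ring in a 6-exo-trig mode, the arene carbon adding to the trigonal acyl carbon whose C=O bond stays outside the ring. No stereocentre is created; C2 comes from step 6 and none of its bonds is made or broken. Site selectivity is secured by the substrate: the two ring-A carbons ortho to the ether oxygen are equivalent and each is activated by three oxygens, the third activated carbon cannot be reached by the three-atom tether, and ring B is deactivated by two halogens and could only close a five-membered ring. The step must preserve the configuration at C2, which could be lost by ionisation of the benzylic C2–O bond or by acid-promoted opening of ring C in 16. Activation without a metal Lewis acid, low temperature and a short reaction time guard against this, and so does ring B: bromine and iodine flank the 4'-methoxy group, twist it out of conjugation and withdraw electron density, so a cation at C2 is poorly stabilised. Only a small excess of anhydride is used, so intermolecular trifluoroacetylation of ring A should not compete with the fast closure, after which the new ketone deactivates the ring.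

Step 10
Reactants: 16 (2S)-5,7-bis(benzyloxy)-2-(3-bromo-5-iodo-4-methoxyphenyl)chroman-4-one
Product: 17 (2S)-2-(3-bromo-5-iodo-4-methoxyphenyl)-5,7-dihydroxychroman-4-one
Conditions: BCl3 (1 M in CH2Cl2, 5 equiv), C6HMe5 (6 equiv), CH2Cl2, −78 °C; MeOH
Reagents that add atoms: none
Why: Lewis-acid debenzylation of aryl benzyl ethers with pentamethylbenzene as a non-basic cation scavenger, which keeps the benzyl cations from alkylating ring A; at −78 °C the hindered, non-chelated 4'-methyl ether and the C2–O1 bond of the electron-poor benzylic position should hold. Hydrogenolysis is excluded by the C–I and C–Br bonds, and the step is placed before the alkenes, which would not survive it.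

Step 11
Reactants: 18 2-methylbut-1-en-3-yne
Product: 19 (E)-tributyl(3-methylbuta-1,3-dienyl)stannane
Conditions: Bu3SnH (1.0 equiv), 18 (1.5 equiv), PtCl2 (5 mol %), XPhos (10 mol %), THF, sealed tube, 50 °C
Reagents that add atoms: tributyltin hydride, CCCC[SnH](CCCC)CCCC
Why: Platinum-catalysed hydrostannation of a terminal alkyne; syn addition with the bulky biarylphosphine directing tin to the terminal carbon should give the (E)-1-stannyl diene, and the 1,1-disubstituted alkene is much less reactive than the alkyne.

Step 12
Reactants: 17 (2S)-2-(3-bromo-5-iodo-4-methoxyphenyl)-5,7-dihydroxychroman-4-one; 19 (E)-tributyl(3-methylbuta-1,3-dienyl)stannane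
Product: 20 (2S)-2-{3-bromo-4-methoxy-5-[(E)-3-methylbuta-1,3-dienyl]phenyl}-5,7-dihydroxychroman-4-one
Conditions: 19 (1.2 equiv), Pd(PPh3)4 (5 mol %), CuI (10 mol %), degassed DMF, 40 °C, dark
Reagents that add atoms: none
Why: Stille coupling; zerovalent palladium inserts into the C–I bond far faster than into the C–Br bond, and the alkenyl group is transferred with retention of the (E) geometry. No base is present, so the free phenols are tolerated and ring C is not opened at C2.

Step 13
Reactants: 20 (2S)-2-{3-bromo-4-methoxy-5-[(E)-3-methylbuta-1,3-dienyl]phenyl}-5,7-dihydroxychroman-4-one; 21 tributyl(3-methylbut-2-enyl)stannane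
Product: 22 (2S)-5,7-dihydroxy-2-{4-methoxy-3-[(E)-3-methylbuta-1,3-dienyl]-5-(3-methylbut-2-enyl)phenyl}chroman-4-one
Conditions: 21 (2 equiv), Pd(PPh3)4 (10 mol %), BHT (cat.), degassed DMF, 90 °C
Reagents that add atoms: none
Why: Stille coupling of an allylic stannane at the remaining C–Br bond; reductive elimination from the aryl(allyl)palladium intermediate at the unsubstituted allyl terminus should give the linear prenyl group. The conditions are neutral, so C2, the phenols and the diene installed in step 12 should be preserved.

## Compound list

1 | 3-bromo-4-hydroxybenzaldehyde | O=Cc1ccc(O)c(Br)c1 | starting material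
2 | 3-bromo-4-hydroxy-5-iodobenzaldehyde | O=Cc1cc(Br)c(O)c(I)c1 | intermediate
3 | 3-bromo-5-iodo-4-methoxybenzaldehyde | COc1c(Br)cc(C=O)cc1I | intermediate
4 | ethyl (triphenylphosphoranylidene)acetate | CCOC(=O)C=P(c1ccccc1)(c1ccccc1)c1ccccc1 | starting material
5 | ethyl (E)-3-(3-bromo-5-iodo-4-methoxyphenyl)prop-2-enoate | CCOC(=O)/C=C/c1cc(Br)c(OC)c(I)c1 | intermediate
6 | (E)-3-(3-bromo-5-iodo-4-methoxyphenyl)prop-2-en-1-ol | COc1c(Br)cc(/C=C/CO)cc1I | intermediate
7 | (E)-3-(3-bromo-5-iodo-4-methoxyphenyl)prop-2-enyl methyl carbonate | COC(=O)OC/C=C/c1cc(Br)c(OC)c(I)c1 | intermediate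
8 | 3,5-bis(benzyloxy)phenol | Oc1cc(OCc2ccccc2)cc(OCc2ccccc2)c1 | starting material
9 | lithium 3,5-bis(benzyloxy)phenoxide | [Li+].[O-]c1cc(OCc2ccccc2)cc(OCc2ccccc2)c1 | intermediate (not isolated)
10 | 1-[(1S)-1-[3,5-bis(benzyloxy)phenoxy]prop-2-enyl]-3-bromo-5-iodo-4-methoxybenzene | COc1c(Br)cc([C@@H](Oc2cc(OCc3ccccc3)cc(OCc3ccccc3)c2)C=C)cc1I | intermediate
11 | 9-[(3S)-3-[3,5-bis(benzyloxy)phenoxy]-3-(3-bromo-5-iodo-4-methoxyphenyl)propyl]-9-borabicyclo[3.3.1]nonane | COc1c(Br)cc([C@@H](Oc2cc(OCc3ccccc3)cc(OCc3ccccc3)c2)CCB2C3CCCC2CCC3)cc1I | intermediate (not isolated)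
12 | (3S)-3-[3,5-bis(benzyloxy)phenoxy]-3-(3-bromo-5-iodo-4-methoxyphenyl)propan-1-ol | COc1c(Br)cc([C@@H](Oc2cc(OCc3ccccc3)cc(OCc3ccccc3)c2)CCO)cc1I | intermediate
13 | (3S)-3-[3,5-bis(benzyloxy)phenoxy]-3-(3-bromo-5-iodo-4-methoxyphenyl)propanal | COc1c(Br)cc([C@@H](Oc2cc(OCc3ccccc3)cc(OCc3ccccc3)c2)CC=O)cc1I | intermediate (not isolated)
14 | (3S)-3-[3,5-bis(benzyloxy)phenoxy]-3-(3-bromo-5-iodo-4-methoxyphenyl)propanoic acid | COc1c(Br)cc([C@@H](Oc2cc(OCc3ccccc3)cc(OCc3ccccc3)c2)CC(=O)O)cc1I | intermediate
15 | (3S)-3-[3,5-bis(benzyloxy)phenoxy]-3-(3-bromo-5-iodo-4-methoxyphenyl)propanoic trifluoroacetic anhydride | COc1c(Br)cc([C@@H](Oc2cc(OCc3ccccc3)cc(OCc3ccccc3)c2)CC(=O)OC(=O)C(F)(F)F)cc1I | intermediate (not isolated)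
16 | (2S)-5,7-bis(benzyloxy)-2-(3-bromo-5-iodo-4-methoxyphenyl)chroman-4-one | COc1c(Br)cc([C@@H]2CC(=O)c3c(OCc4ccccc4)cc(OCc4ccccc4)cc3O2)cc1I | intermediate
17 | (2S)-2-(3-bromo-5-iodo-4-methoxyphenyl)-5,7-dihydroxychroman-4-one | COc1c(Br)cc([C@@H]2CC(=O)c3c(O)cc(O)cc3O2)cc1I | intermediate
18 | 2-methylbut-1-en-3-yne | C=C(C)C#C | starting material
19 | (E)-tributyl(3-methylbuta-1,3-dienyl)stannane | C=C(C)/C=C/[Sn](CCCC)(CCCC)CCCC | intermediate
20 | (2S)-2-{3-bromo-4-methoxy-5-[(E)-3-methylbuta-1,3-dienyl]phenyl}-5,7-dihydroxychroman-4-one | C=C(C)/C=C/c1cc([C@@H]2CC(=O)c3c(O)cc(O)cc3O2)cc(Br)c1OC | intermediate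
21 | tributyl(3-methylbut-2-enyl)stannane | CCCC[Sn](CCCC)(CCCC)CC=C(C)C | starting material
22 | (2S)-5,7-dihydroxy-2-{4-methoxy-3-[(E)-3-methylbuta-1,3-dienyl]-5-(3-methylbut-2-enyl)phenyl}chroman-4-one | C=C(C)/C=C/c1cc([C@@H]2CC(=O)c3c(O)cc(O)cc3O2)cc(CC=C(C)C)c1OC | target

Total step count: 13. Longest linear sequence: 12 steps (steps 1 to 10, then 12 and 13, from 1 to 22); step 11 is a one-step side branch.

## Steps least certain to work

**Step 9 (key step).** The most likely failure is erosion of the configuration at C2, either by reversible ionisation of the benzylic C–O bond in the acidic medium or by acid-promoted opening and reclosure of ring C. A second risk is consumption of ring A by intermolecular trifluoroacetylation. The fallback gives up the C4–C4a closure and closes ring C at O1–C2, then resolves. It sets out from aldehyde 3. Claisen–Schmidt condensation of 3 with 1-[2,4-bis(benzyloxy)-6-hydroxyphenyl]ethanone F1 (KOH, EtOH, rt) should give (E)-1-[2,4-bis(benzyloxy)-6-hydroxyphenyl]-3-(3-bromo-5-iodo-4-methoxyphenyl)prop-2-en-1-one F2. Oxa-Michael closure (NaOAc, EtOH, reflux) should give racemic 5,7-bis(benzyloxy)-2-(3-bromo-5-iodo-4-methoxyphenyl)chroman-4-one F3. Kinetic resolution by asymmetric transfer hydrogenation with RuCl(p-cymene)[TsDPEN] in HCO2H/Et3N follows, using the catalyst enantiomer that reduces the (2R)-ketone to (2R,4R)-5,7-bis(benzyloxy)-2-(3-bromo-5-iodo-4-methoxyphenyl)chroman-4-ol F4. This leaves the (2S)-ketone, and the route is rejoined at 16. At most half of the material is kept.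

**Step 6.** Possible failures are a poor branched-to-linear ratio or poor facial selectivity with this doubly halogenated cinnamyl unit, C-allylation of the very electron-rich phenoxide at its ring carbons, and catalyst deactivation by the aryl iodide. The fallback replaces catalytic etherification by substitution with inversion at a preformed carbinol, and sets out from aldehyde 3. Asymmetric allylation with the enantiomer of B-allyldiisopinocampheylborane that gives the (R)-alcohol (Et2O, −78 °C; NaOH, H2O2) should give (1R)-1-(3-bromo-5-iodo-4-methoxyphenyl)but-3-en-1-ol F5. Mitsunobu etherification with phenol 8 (PPh3, DIAD, toluene, 0 °C) should invert the carbinol; the electron-poor ring B disfavours an ionising pathway. It gives 1-[(1S)-1-[3,5-bis(benzyloxy)phenoxy]but-3-enyl]-3-bromo-5-iodo-4-methoxybenzene F6. Oxidative cleavage of the terminal alkene (OsO4 cat., NaIO4, 2,6-lutidine, dioxane/H2O) returns the route at aldehyde 13, which is oxidised to 14 under the conditions of step 8.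

**Step 13.** Possible failures are allyl transposition giving the 1,1-dimethylallyl isomer, migration of the double bond into conjugation, Heck-type insertion of the aryl-palladium intermediate into the diene already present, and thermal loss of the diene during a slow coupling at the bromide. The fallback changes the order and the way the prenyl group is made, so that the diene is installed last. It sets out from 17. Stille coupling with allyltributylstannane at the iodide (Pd(PPh3)4, DMF, 60 °C) should give (2S)-2-[3-bromo-4-methoxy-5-(prop-2-enyl)phenyl]-5,7-dihydroxychroman-4-one F7. Cross-metathesis with 2-methylbut-2-ene (second-generation Grubbs catalyst, RuCl2(H2IMes)(PCy3)(=CHPh), CH2Cl2, 40 °C) should give (2S)-2-[3-bromo-4-methoxy-5-(3-methylbut-2-enyl)phenyl]-5,7-dihydroxychroman-4-one F8. Stille coupling of F8 with stannane 19 at the bromide (Pd(PPh3)4, DMF, 90 °C) rejoins the route at 22.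

**Step 11.** Possible failures are addition of tin to the internal alkyne carbon, which the conjugated alkene favours with some catalysts, incomplete (E) selectivity, and evaporative loss of the volatile enyne. The fallback fixes regiochemistry and geometry by hydrometalation with zirconium and sets out from 18. Hydrozirconation with Cp2Zr(H)Cl (THF, rt) followed by iodinolysis (I2, 0 °C) should give (E)-1-iodo-3-methylbuta-1,3-diene F9, kept in solution. Iodine–lithium exchange (t-BuLi, Et2O, −78 °C) and quenching with Bu3SnCl rejoin the route at 19.

## Further compounds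

F1 | step 9 | 1-[2,4-bis(benzyloxy)-6-hydroxyphenyl]ethanone | CC(=O)c1c(O)cc(OCc2ccccc2)cc1OCc1ccccc1
F2 | step 9 | (E)-1-[2,4-bis(benzyloxy)-6-hydroxyphenyl]-3-(3-bromo-5-iodo-4-methoxyphenyl)prop-2-en-1-one | COc1c(Br)cc(/C=C/C(=O)c2c(O)cc(OCc3ccccc3)cc2OCc2ccccc2)cc1I
F3 | step 9 | racemic 5,7-bis(benzyloxy)-2-(3-bromo-5-iodo-4-methoxyphenyl)chroman-4-one | COc1c(Br)cc(C2CC(=O)c3c(OCc4ccccc4)cc(OCc4ccccc4)cc3O2)cc1I
F4 | step 9 | (2R,4R)-5,7-bis(benzyloxy)-2-(3-bromo-5-iodo-4-methoxyphenyl)chroman-4-ol | COc1c(Br)cc([C@H]2C[C@@H](O)c3c(OCc4ccccc4)cc(OCc4ccccc4)cc3O2)cc1I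
F5 | step 6 | (1R)-1-(3-bromo-5-iodo-4-methoxyphenyl)but-3-en-1-ol | COc1c(Br)cc([C@H](O)CC=C)cc1I
F6 | step 6 | 1-[(1S)-1-[3,5-bis(benzyloxy)phenoxy]but-3-enyl]-3-bromo-5-iodo-4-methoxybenzene | COc1c(Br)cc([C@@H](Oc2cc(OCc3ccccc3)cc(OCc3ccccc3)c2)CC=C)cc1I
F7 | step 13 | (2S)-2-[3-bromo-4-methoxy-5-(prop-2-enyl)phenyl]-5,7-dihydroxychroman-4-one | C=CCc1cc([C@@H]2CC(=O)c3c(O)cc(O)cc3O2)cc(Br)c1OC
F8 | step 13 | (2S)-2-[3-bromo-4-methoxy-5-(3-methylbut-2-enyl)phenyl]-5,7-dihydroxychroman-4-one | CC(C)=CCc1cc([C@@H]2CC(=O)c3c(O)cc(O)cc3O2)cc(Br)c1OC
F9 | step 11 | (E)-1-iodo-3-methylbuta-1,3-diene | C=C(C)/C=C/I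
A1 | alternative 1 | (2S)-5,7-bis(tert-butyldimethylsilyloxy)-2-{4-methoxy-3-[(E)-3-methylbuta-1,3-dienyl]-5-(3-methylbut-2-enyl)phenyl}chroman-4-one | C=C(C)/C=C/c1cc([C@@H]2CC(=O)c3c(O[Si](C)(C)C(C)(C)C)cc(O[Si](C)(C)C(C)(C)C)cc3O2)cc(CC=C(C)C)c1OC
A2 | alternative 1 | 1-[2,4-bis(tert-butyldimethylsilyloxy)-6-{methoxy[4-methoxy-3-((E)-3-methylbuta-1,3-dienyl)-5-(3-methylbut-2-enyl)phenyl]methoxy}phenyl]-1-(tert-butyldimethylsilyloxy)ethene (acetal carbon not defined) | C=C(O[Si](C)(C)C(C)(C)C)c1c(O[Si](C)(C)C(C)(C)C)cc(O[Si](C)(C)C(C)(C)C)cc1OC(OC)c1cc(/C=C/C(C)=C)c(OC)c(CC=C(C)C)c1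
A3 | alternative 2 | (2S)-2-(3-bromo-5-iodo-4-methoxyphenyl)-2,3-dihydro-4H-pyran-4-one | COc1c(Br)cc([C@@H]2CC(=O)C=CO2)cc1I
A4 | alternative 2 | (E)-1-methoxy-3-(trimethylsilyloxy)buta-1,3-diene | CO/C=C/C(=C)O[Si](C)(C)C
A5 | alternative 3 | (2S,4S)-5,7-bis(benzyloxy)-2-(3-bromo-5-iodo-4-methoxyphenyl)-4-methoxychroman | COc1c(Br)cc([C@@H]2C[C@H](OC)c3c(OCc4ccccc4)cc(OCc4ccccc4)cc3O2)cc1I
A6 | alternative 3 | 1-bromo-5-ethenyl-3-iodo-2-methoxybenzene | C=Cc1cc(Br)c(OC)c(I)c1
A7 | alternative 3 | 3,5-bis(benzyloxy)-2-(dimethoxymethyl)phenol | COC(OC)c1c(O)cc(OCc2ccccc2)cc1OCc1ccccc1
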